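**Plan**

- Retrosynthesis: the quinone hydroxy group goes back to a methoxy group and quinone ring A to a 1,2,4,5-tetramethoxybenzene. The side chain is then cut at C1–C2 and at C3–CH3 (C1 = CH2 on ring A, C2=C3 = chain alkene, C4 and C5 = the two CH2 groups, C6 = stereocentre of cyclohexene ring B).
- Enabling feature: the C2=C3 alkene is E-trisubstituted, carries its methyl on C3 and is separated from ring A only by C1. This is the pattern left by syn CH3–metal addition to a terminal C2≡C3 alkyne followed by benzylation at C2.
- Forward: ring B comes ready-made from α-ionone (conjugate reduction, methyl ketone to terminal alkyne) and ring A from 1,2,4,5-tetramethoxybenzene (formylation, reduction, chlorination). The two are joined with Al(CH3)3 in one pot without ring formation; ring A is then oxidised to the quinone and one methoxy group is hydrolysed.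
- Stereochemistry: the only stereocentre, C6 (S), is secured by resolving racemic α-ionone as a menthyl carbazone and is not touched afterwards. The E geometry of C2=C3 comes from the syn carbometalation and is retained in the coupling.

Key step: step 9

Remark: in step 2 the less soluble hydrazone has to be the one pairing the menthyl carbazate with (S)-α-ionone; the pairing is chosen by the enantiomer of menthyl chloroformate used.

**Route**

Step 1
Reactants: 1 menthyl chloroformate
Product: 2 menthyl carbazate
Conditions: N2H4·H2O (3 equiv), Et2O, 0 °C to rt
Reagents that add atoms: hydrazine (used as the hydrate), NN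
Why: Acyl substitution at the chloroformate by hydrazine (carbamate formation) should give the carbazate, the excess hydrazine taking up HCl and suppressing double acylation, while the three menthyl stereocentres are spectators.

Step 2
Reactants: 3 racemic α-ionone; 2 menthyl carbazate (the enantiomer that makes 4 the less soluble hydrazone)
Product: 4 menthyl carbazone of (S)-α-ionone (E at C=N, E at C=C)
Conditions: NaOAc, AcOH, EtOH, 60 °C; then fractional crystallisation from EtOH to constant rotation
Reagents that add atoms: none
Why: Buffered condensation of the ketone with the carbazate (hydrazone formation) turns the two enantiomers of 3 into diastereomers of different solubility, so that fractional crystallisation (classical resolution) should deliver the less soluble one, and this selection fixes the C6 configuration of the target.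

Step 3
Reactants: 4 menthyl carbazone of (S)-α-ionone
Product: 5 (S)-(−)-α-ionone
Conditions: aq. phthalic acid, steam distillation; carbazate 2 recovered from the residue
Reagents that add atoms: water, O
Why: Acid-catalysed hydrolysis of the N-acylhydrazone, driven by removal of the volatile ketone with steam, should release the enone under conditions too mild to form the dienol through C6 or to move the ring double bond into conjugation.

Step 4
Reactants: 5 (S)-(−)-α-ionone
Product: 6 (S)-dihydro-α-ionone, (S)-4-(2,6,6-trimethylcyclohex-2-en-1-yl)butan-2-one
Conditions: Bu3SnH (1.2 equiv), Pd(PPh3)4 (2 mol %), AcOH (1.5 equiv), THF, rt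
Reagents that add atoms: none
Why: Palladium-catalysed 1,4-hydrostannation of the enone followed by protonolysis of the tin enolate (conjugate reduction) should saturate only the electron-poor C=C, leaving the isolated trisubstituted ring alkene and the C6 centre, which is never deprotonated, unchanged.

Step 5
Reactants: 6 (S)-dihydro-α-ionone
Product: 8 (S)-6-(but-3-yn-1-yl)-1,5,5-trimethylcyclohex-1-ene, via enol diethyl phosphate 7 (not isolated)
Conditions: LiN(i-Pr)2 (1.05 equiv), THF, −78 °C; ClP(O)(OEt)2, −78 °C to rt; then LiN(i-Pr)2 (2.3 equiv), THF, −78 °C to rt; aq. NH4Cl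
Reagents that add atoms: none
Why: Kinetic deprotonation at the methyl group and O-phosphorylation give the terminal enol phosphate, from which excess amide base eliminates diethyl phosphate (methyl ketone to terminal alkyne by enol phosphate elimination) and holds the product as its acetylide, which should prevent drift to the allene or the internal alkyne, while C6 is remote and not acidic.

Step 6
Reactants: 9 1,2,4,5-tetramethoxybenzene
Product: 11 2,3,5,6-tetramethoxybenzaldehyde, via aryllithium 10 (not isolated)
Conditions: n-BuLi (1.05 equiv), THF, 0 °C to rt; DMF, 0 °C; aq. NH4Cl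
Reagents that add atoms: N,N-dimethylformamide, CN(C)C=O
Why: Directed ortho-lithiation at a ring CH flanked by two methoxy groups followed by formylation with DMF should give the mono-aldehyde, since the two free positions are equivalent and only one equivalent of base is used.

Step 7
Reactants: 11 2,3,5,6-tetramethoxybenzaldehyde
Product: 12 (2,3,5,6-tetramethoxyphenyl)methanol
Conditions: NaBH4, MeOH, 0 °C
Reagents that add atoms: none
Why: Hydride reduction of the aryl aldehyde with NaBH4 is chemoselective and leaves the four aryl methyl ethers untouched.

Step 8
Reactants: 12 (2,3,5,6-tetramethoxyphenyl)methanol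
Product: 13 3-(chloromethyl)-1,2,4,5-tetramethoxybenzene
Conditions: SOCl2, pyridine, CH2Cl2, 0 °C; used without purification
Reagents that add atoms: thionyl chloride, ClS(Cl)=O
Why: Deoxychlorination through the chlorosulfite with pyridine as HCl scavenger (nucleophilic substitution at an activated benzylic carbon) avoids the free acid that could trigger Friedel–Crafts self-condensation of this electron-rich benzylic system.

Step 9
Reactants: 8 (S)-6-(but-3-yn-1-yl)-1,5,5-trimethylcyclohex-1-ene; 14 trimethylaluminium; 13 3-(chloromethyl)-1,2,4,5-tetramethoxybenzene
Product: 16 1,2,4,5-tetramethoxy-3-{(E)-3-methyl-5-[(S)-2,6,6-trimethylcyclohex-2-en-1-yl]pent-2-en-1-yl}benzene, via alkenylalane 15 (not isolated)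
Conditions: Al(CH3)3 (2 equiv), Cp2ZrCl2 (0.25 equiv), ClCH2CH2Cl, 0 °C to rt; volatiles removed, THF; then 13, NiCl2(PPh3)2 (3 mol %)/n-BuLi (6 mol %), THF, 0 °C to rt
Reagents that add atoms: none
Why: Cp2ZrCl2 and Al(CH3)3 form an electrophilic methylzirconocene species that adds CH3 and metal syn across the terminal C2≡C3 triple bond of 8, methyl going to the internal carbon C3 and the metal to the unhindered terminus C2, and exchange of zirconium for aluminium leaves the (E)-alkenylalane 15. Zerovalent nickel, formed from NiCl2(PPh3)2 and n-BuLi, inserts into the benzylic C–Cl bond of 13, takes over the alkenyl group from aluminium and releases 16 by reductive elimination, which forms C1–C2 with retention of the double-bond geometry. The closest known reaction type is the Negishi zirconium-catalysed methylalumination of terminal alkynes joined in one pot to the nickel-catalysed coupling of alkenylalanes with benzylic chlorides, an established entry to prenylated hydroquinone ethers. No ring is closed and no stereocentre is created; the step only has to deliver the methyl on C3 and the E geometry, and both follow from the terminal alkyne itself through syn addition with the metal at the less substituted carbon. The trisubstituted ring alkene is too hindered to be carbometalated and C6 is neither acidic nor on the reaction path, so the (S) centre should pass unchanged. Stripping the excess Al(CH3)3 and coupling in THF tames the Lewis acidity, so that the electron-rich chloride 13 should be neither ionised nor methylated.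

Step 10
Reactants: 16 1,2,4,5-tetramethoxy-3-{(E)-3-methyl-5-[(S)-2,6,6-trimethylcyclohex-2-en-1-yl]pent-2-en-1-yl}benzene
Product: 17 2,5-dimethoxy-3-{(E)-3-methyl-5-[(S)-2,6,6-trimethylcyclohex-2-en-1-yl]pent-2-en-1-yl}cyclohexa-2,5-diene-1,4-dione
Conditions: (NH4)2Ce(NO3)6 (2.5 equiv), MeCN/H2O, 0 °C
Reagents that add atoms: water, O
Why: Oxidative demethylation of the electron-rich arene by tetravalent cerium (arene radical cation, addition of water, loss of methanol) should give the para-quinone, and because either para pair of methoxy-bearing carbons leads to the same 2,5-dimethoxy-3-alkylquinone only ortho-quinone formation has to be held down by low temperature and short contact, the isolated alkenes being inert to the oxidant under these conditions.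

Step 11
Reactants: 17 2,5-dimethoxy-3-{(E)-3-methyl-5-[(S)-2,6,6-trimethylcyclohex-2-en-1-yl]pent-2-en-1-yl}cyclohexa-2,5-diene-1,4-dione
Product: 18 2-hydroxy-5-methoxy-3-{(E)-3-methyl-5-[(S)-2,6,6-trimethylcyclohex-2-en-1-yl]pent-2-en-1-yl}cyclohexa-2,5-diene-1,4-dione (target)
Conditions: 70% aq. HClO4, THF, 0 °C to rt
Reagents that add atoms: water, O
Why: Acid-catalysed addition–elimination of water at a vinylogous ester carbon (vinylogous ester hydrolysis) should take place at the methoxy group wedged between the side chain and a carbonyl, which is twisted out of conjugation and relieved of strain on hydrolysis, in preference to the unhindered methoxy group next to the ring CH.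

**Compound list**

1 | menthyl chloroformate (one enantiomer; the SMILES omit the menthyl configuration throughout) | ClC(=O)OC1CC(C)CCC1C(C)C | starting material
2 | menthyl carbazate (menthyl hydrazinecarboxylate) | NNC(=O)OC1CC(C)CCC1C(C)C | intermediate
3 | racemic α-ionone, (E)-4-(2,6,6-trimethylcyclohex-2-en-1-yl)but-3-en-2-one | CC(=O)/C=C/C1C(C)=CCCC1(C)C | starting material
4 | menthyl N'-{(E,3E)-4-[(S)-2,6,6-trimethylcyclohex-2-en-1-yl]but-3-en-2-ylidene}carbazate | C/C(=N\NC(=O)OC1CC(C)CCC1C(C)C)/C=C/[C@@H]2C(C)=CCCC2(C)C | intermediate
5 | (S)-(−)-α-ionone | CC(=O)/C=C/[C@@H]1C(C)=CCCC1(C)C | intermediate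
6 | (S)-dihydro-α-ionone, (S)-4-(2,6,6-trimethylcyclohex-2-en-1-yl)butan-2-one | CC(=O)CC[C@@H]1C(C)=CCCC1(C)C | intermediate
7 | diethyl 4-[(S)-2,6,6-trimethylcyclohex-2-en-1-yl]but-1-en-2-yl phosphate | C=C(OP(=O)(OCC)OCC)CC[C@@H]1C(C)=CCCC1(C)C | intermediate (not isolated)
8 | (S)-6-(but-3-yn-1-yl)-1,5,5-trimethylcyclohex-1-ene | C#CCC[C@@H]1C(C)=CCCC1(C)C | intermediate
9 | 1,2,4,5-tetramethoxybenzene | COc1cc(OC)c(OC)cc1OC | starting material
10 | (2,3,5,6-tetramethoxyphenyl)lithium | [Li]c1c(OC)c(OC)cc(OC)c1OC | intermediate (not isolated)
11 | 2,3,5,6-tetramethoxybenzaldehyde | COc1cc(OC)c(OC)c(C=O)c1OC | intermediate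
12 | (2,3,5,6-tetramethoxyphenyl)methanol | COc1cc(OC)c(OC)c(CO)c1OC | intermediate
13 | 3-(chloromethyl)-1,2,4,5-tetramethoxybenzene | COc1cc(OC)c(OC)c(CCl)c1OC | intermediate
14 | trimethylaluminium, Al(CH3)3 | C[Al](C)C | starting material
15 | dimethyl{(E)-2-methyl-4-[(S)-2,6,6-trimethylcyclohex-2-en-1-yl]but-1-en-1-yl}alane | C[Al](C)/C=C(\C)CC[C@@H]1C(C)=CCCC1(C)C | intermediate (not isolated)
16 | 1,2,4,5-tetramethoxy-3-{(E)-3-methyl-5-[(S)-2,6,6-trimethylcyclohex-2-en-1-yl]pent-2-en-1-yl}benzene | COc1cc(OC)c(OC)c(C/C=C(\C)CC[C@@H]2C(C)=CCCC2(C)C)c1OC | intermediate
17 | 2,5-dimethoxy-3-{(E)-3-methyl-5-[(S)-2,6,6-trimethylcyclohex-2-en-1-yl]pent-2-en-1-yl}cyclohexa-2,5-diene-1,4-dione | COC1=CC(=O)C(OC)=C(C/C=C(\C)CC[C@@H]2C(C)=CCCC2(C)C)C1=O | intermediate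
18 | 2-hydroxy-5-methoxy-3-{(E)-3-methyl-5-[(S)-2,6,6-trimethylcyclohex-2-en-1-yl]pent-2-en-1-yl}cyclohexa-2,5-diene-1,4-dione | COC1=CC(=O)C(O)=C(C/C=C(\C)CC[C@@H]2C(C)=CCCC2(C)C)C1=O | target

**Step count and risks**

Total step count: 11. Longest linear sequence: 8 steps (steps 1, 2, 3, 4, 5, 9, 10, 11).

Steps most likely to fail:

1. Step 2. The two diastereomeric hydrazones may co-crystallise, so that the solid never reaches diastereomeric purity. The fallback sets out from racemic 3 and comes back at 5. The enantiomers of 3 are separated directly by preparative chromatography on a chiral stationary phase (cellulose tris(3,5-dimethylphenylcarbamate), supercritical CO2/2-propanol), and the levorotatory fraction is taken on. Steps 1 to 3 fall away and no new compound arises (F0).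

2. Step 9. The Lewis-acidic aluminium species may ionise the electron-rich benzylic chloride, which then alkylates the free ring position of another molecule. Methyl instead of alkenyl may be transferred to nickel, or the chloride may homocouple. The fallback sets out from 8 (through alane 15) and from 13, and comes back at 16. The alane solution is quenched with I2 in THF at −30 °C to give (S)-6-[(E)-4-iodo-3-methylbut-3-en-1-yl]-1,5,5-trimethylcyclohex-1-ene F1, which is isolated. Chloride 13 is converted with zinc dust and LiCl in THF into (2,3,5,6-tetramethoxybenzyl)zinc chloride F2. Negishi coupling of F1 with F2 under Pd(PPh3)4 in THF at rt then forms the same C1–C2 bond with retention of the E geometry and with no aluminium Lewis acid present.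

3. Step 11. The strong acid may protonate the trisubstituted alkenes, causing migration of the ring double bond or cation–olefin cyclisation of the side chain, or the hydrolysis may not distinguish the two methoxy groups. The fallback sets out from 17 and comes back at 18. Both vinylogous esters are saponified with aqueous NaOH in THF/MeOH, and acidification gives 2,5-dihydroxy-3-{(E)-3-methyl-5-[(S)-2,6,6-trimethylcyclohex-2-en-1-yl]pent-2-en-1-yl}cyclohexa-2,5-diene-1,4-dione F3. This vinylogous acid is then mono-etherified with MeOH and catalytic BF3·OEt2 at rt, where the unhindered oxygen remote from the side chain should react first.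

**Further compounds**

F0 | step 2 | none | none
F1 | step 9 | (S)-6-[(E)-4-iodo-3-methylbut-3-en-1-yl]-1,5,5-trimethylcyclohex-1-ene | I/C=C(\C)CC[C@@H]1C(C)=CCCC1(C)C
F2 | step 9 | (2,3,5,6-tetramethoxybenzyl)zinc chloride | COc1cc(OC)c(OC)c(C[Zn]Cl)c1OC
F3 | step 11 | 2,5-dihydroxy-3-{(E)-3-methyl-5-[(S)-2,6,6-trimethylcyclohex-2-en-1-yl]pent-2-en-1-yl}cyclohexa-2,5-diene-1,4-dione | OC1=CC(=O)C(O)=C(C/C=C(\C)CC[C@@H]2C(C)=CCCC2(C)C)C1=O
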